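**Retrosynthetic overview**
1. Target 6 ⇒ benzyl ester 5: cleavage of the C7 ester O–CH2Ph bond (neutral hydrogenolysis, last step).
2. 5 ⇒ alkene 3: C16–O disconnection, a Markovnikov radical hydration of the 16(17) exocyclic methylene with oxygen delivered to the exo face; this sets the only stereocentre made in the route.
3. 3 ⇒ gibberellin A-four (1): carboxylate O-benzylation.
4. Ring order: no ring is built. Rings A, B, C, D and the 19,10-γ-lactone, with eight of the nine stereocentres, arrive intact in 1.

Assumption: gibberellin A-four (CAS 468-44-0), a fermentation product sold as a catalogue reagent, counts as a commercially available starting material, so the route is a three-step relay (partial) synthesis from it rather than a de novo construction of the skeleton.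

Throughout, "exo" at C16 means the face turned toward the one-carbon C14 bridge of the bicyclo[3.2.1]octane, and "endo" the face turned toward the C11–C12 bridge.

**Route**

Step 1
Reactants: 1 gibberellin A-four
Product: 3 gibberellin A-four 7-benzyl ester, via potassium carboxylate 2 (not isolated)
Conditions: KHCO3 (1.5 equiv), BnBr (1.2 equiv), DMF, rt, 16 h
Reagents that add atoms: benzyl bromide (BnBr), SMILES BrCc1ccccc1
Why: Carboxylate O-alkylation (SN2 on benzyl bromide) is insensitive to the hindrance around C7, and bicarbonate is too weak a base to deprotonate the 3-OH, open the lactone or trigger retro-aldol epimerisation at C3, so the ester forms chemoselectively with all eight stereocentres untouched and no new one created.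

Step 2
Reactants: 3 gibberellin A-four 7-benzyl ester
Product: 5 gibberellin A-two 7-benzyl ester, via tertiary 16-hydroperoxide 4 (not isolated)
Conditions: Mn(dpm)3 [dpm = 2,2,6,6-tetramethylheptane-3,5-dionate] (10 mol %), PhSiH3 (2.5 equiv), O2 (1 atm), 2-propanol/CH2Cl2, 0 °C to rt; then PPh3 (1.5 equiv), rt, 1 h
Reagents that add atoms: dioxygen (O2), SMILES O=O
Why: In this Mukaiyama hydration (metal-hydride hydrogen-atom transfer) the manganese hydride delivers H to the terminal C17 to give the tertiary C16 radical, which captures O2 on the open exo face, so that after PPh3 reduces the O–O bond with retention at carbon the 16-OH is exo and the new methyl endo as in the target, while ester, lactone and 3-OH are inert under these neutral radical conditions.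

Step 3
Reactants: 5 gibberellin A-two 7-benzyl ester
Product: 6 gibberellin A-two
Conditions: H2 (1 atm), 10% Pd/C, EtOAc, rt
Reagents that add atoms: none
Why: Catalytic hydrogenolysis of the benzylic C–O bond over palladium frees the acid under neutral conditions that leave the tertiary and secondary alcohols, the saturated γ-lactone and all nine stereocentres untouched (no alkene remains to be reduced), and it avoids the basic hydrolysis that would epimerise C3.

**Compound list**

1 | gibberellin A-four (natural enantiomer, CAS 468-44-0): C19 gibberellin with 3β-OH (cis to the C4 methyl, trans to the lactone bridge), 19→10 γ-lactone, C7 carboxylic acid on C6 (cis to H-5, on the face of the C15–C16 bridge), exocyclic 16(17)-methylene | C[C@@]12C(=O)O[C@]3(CC[C@@H]1O)[C@@H]1CC[C@@H]4C[C@]1(CC4=C)[C@@H](C(=O)O)[C@@H]32 | starting material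
2 | potassium 7-carboxylate of gibberellin A-four (formed in the flask, all stereocentres as in 1) | C[C@@]12C(=O)O[C@]3(CC[C@@H]1O)[C@@H]1CC[C@@H]4C[C@]1(CC4=C)[C@@H](C(=O)[O-])[C@@H]32.[K+] | intermediate
3 | gibberellin A-four 7-benzyl ester (as 1, CO2H replaced by CO2CH2Ph) | C[C@@]12C(=O)O[C@]3(CC[C@@H]1O)[C@@H]1CC[C@@H]4C[C@]1(CC4=C)[C@@H](C(=O)OCc5ccccc5)[C@@H]32 | intermediate
4 | 16-hydroperoxy-16-methyl benzyl ester (formed in the flask): C16 carries OOH exo (syn to the C14 bridge) and CH3 endo, rest as 3 | C[C@@]12C(=O)O[C@]3(CC[C@@H]1O)[C@@H]1CC[C@@H]4C[C@]1(C[C@@]4(C)OO)[C@@H](C(=O)OCc5ccccc5)[C@@H]32 | intermediate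
5 | gibberellin A-two 7-benzyl ester: C16 carries OH exo (syn to the C14 bridge) and CH3 endo, rest as 3 | C[C@@]12C(=O)O[C@]3(CC[C@@H]1O)[C@@H]1CC[C@@H]4C[C@]1(C[C@@]4(C)O)[C@@H](C(=O)OCc5ccccc5)[C@@H]32 | intermediate
6 | gibberellin A-two: 3β,16-exo-dihydroxy-16-endo-methyl C19 gibberellin 19,10-lactone 7-oic acid | C[C@@]12C(=O)O[C@]3(CC[C@@H]1O)[C@@H]1CC[C@@H]4C[C@]1(C[C@@]4(C)O)[C@@H](C(=O)O)[C@@H]32 | target

**Totals**

Total step count: 3. Longest linear sequence: 3 steps (1 → 3 → 5 → 6).

**Steps most likely to fail, with fallbacks**

Step 2 is the riskiest. The C16 radical can be reduced to the 16-methyl alkane instead of trapping O2, and the exo/endo ratio of O2 capture is expected rather than proven on this exact substrate. The fallback sets out from 3 and returns at 5 by an ionic oxymercuration–demercuration. Hg(OAc)2 in THF/water at rt gives 17-(acetoxymercurio)-16-exo-hydroxy-16,17-dihydrogibberellin A-four 7-benzyl ester F1, in which water has added to the tertiary C16 of the mercurinium ion from the exo face, as it does with 2-methylenenorbornane. Brief treatment with NaBH4 in cold dilute aqueous NaOH (0 °C, minutes, to spare C3 and the ester) replaces C–Hg by C–H and gives 5.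

Step 3 is next. Phosphorus or silicon residues carried from step 2 can poison the palladium surface and stall the hydrogenolysis. The fallback sets out from 1 and returns at 6 with an ester that is removed by nucleophilic dealkylation instead of hydrogenolysis. Iodomethane and KHCO3 in DMF (again through carboxylate 2) give gibberellin A-four 7-methyl ester F2. The same Mn(dpm)3/PhSiH3/O2 hydration passes through the methyl ester 16-exo-hydroperoxide F3 and, after PPh3, gives gibberellin A-two 7-methyl ester F4. Lithium propanethiolate (LiSPr) in HMPA at 0 °C to rt then attacks the ester methyl group, which leaves as methyl propyl sulfide, and cold dilute acid work-up delivers 6. The γ-lactone is spared because its alkyl oxygen sits on the tertiary C10.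

Step 1 is the least risky. The possible problems are sluggish alkylation of the hindered acid or trace C3 epimerisation on long exposure to base. The fallback sets out from 1 and returns at 6 without any protecting group. The free acid is submitted directly to the Mn(dpm)3/PhSiH3/O2 conditions, with extra silane to allow for transient silyl ester formation, giving the 16-exo-hydroperoxy acid F5. PPh3 reduces this in the same flask to 6, which is then purified by reversed-phase chromatography.

**Further compounds**

F1 | step 2 | 17-(acetoxymercurio)-16-exo-hydroxy-16,17-dihydrogibberellin A-four 7-benzyl ester | C[C@@]12C(=O)O[C@]3(CC[C@@H]1O)[C@@H]1CC[C@@H]4C[C@]1(C[C@@]4(C[Hg]OC(C)=O)O)[C@@H](C(=O)OCc5ccccc5)[C@@H]32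
F2 | step 3 | gibberellin A-four 7-methyl ester | C[C@@]12C(=O)O[C@]3(CC[C@@H]1O)[C@@H]1CC[C@@H]4C[C@]1(CC4=C)[C@@H](C(=O)OC)[C@@H]32
F3 | step 3 | 16-exo-hydroperoxy-16-endo-methyl methyl ester (hydroperoxide of F2) | C[C@@]12C(=O)O[C@]3(CC[C@@H]1O)[C@@H]1CC[C@@H]4C[C@]1(C[C@@]4(C)OO)[C@@H](C(=O)OC)[C@@H]32
F4 | step 3 | gibberellin A-two 7-methyl ester | C[C@@]12C(=O)O[C@]3(CC[C@@H]1O)[C@@H]1CC[C@@H]4C[C@]1(C[C@@]4(C)O)[C@@H](C(=O)OC)[C@@H]32
F5 | step 1 | 16-exo-hydroperoxy-16-endo-methyl free acid (16-hydroperoxide corresponding to gibberellin A-two) | C[C@@]12C(=O)O[C@]3(CC[C@@H]1O)[C@@H]1CC[C@@H]4C[C@]1(C[C@@]4(C)OO)[C@@H](C(=O)O)[C@@H]32
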